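A small charge of J meets a gas held at constant pressure, and we ask how much of that J ends as J.Z.

    X ⇌ Z, rate k1*(csat - [Z]) (k1 = 2.36 × 10⁻⁵ /s, csat = 3.3 mM)
    J + Z → J.Z (k2 = 0.0107 /M/s)
    Z + J.Z → Z.J.Z (k3 = 0.0190 /M/s)
    L ⇌ J.Z, rate k4*(cs4 - [J.Z]) while solid is left; crystals form when [J.Z] > cs4 (cs4 = 0.56 mM, k4 = 9.51 × 10⁻⁵ /s)

J 0.050 M; X 3.3 mM (held); time 6.0 d

- violet: doubling the dissolution coefficient of step 4, all else as stated
- amber: doubling the solubility in step 4, all else as stated
- teal: doubling the transfer coefficient of step 1, all else as stated
- green: doubling the saturation concentration of X, all else as stated

- what is said of J.Z includes L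
- L is a solid; its amount is given per volume of the solution
- at the start none of Z is dissolved
- run time (flask): 6.0 d

* J.Z and L together at 6.0 d, in percent of the J charged
* the change that raises the amount of J.Z and L together at 6.0 d, in percent of the J charged most ("none" if none brings more than 2 percentage points) (violet / amber / teal / green / none)
* amount of J.Z and L together at 6.0 d, in percent of the J charged, after green

1. First estimate: into an empty solution, the transfer step delivers a gas budget of 40.4 mM, or 80.7 % of the charge.

2. Objection: is the solution empty? By reaction with J as charged, Z has a half-life of 0.36 h, far shorter than the run. Its first-order loss to J as charged is also faster than the transfer coefficient, so we take transfer as the rate-limiting step and Z as low, made about as fast as it is used.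

3. Objection: Z has other exits, back to the gas and into Z.J.Z. The second exit depends on dissolved J.Z. Crystals relax that level quickly, so at full supply we put it near 1.38 mM.

4. With Z made as fast as it is used and dissolved J.Z held at that level, the supply is shared among the exits of Z. Integrating the loss of J in closed form gives

J used + K · ln(J charged / J left) = budget,

where K is the loss level, the J concentration at which the other exits take as much Z as J does: 4.65 mM.

5. Taking the logarithm as one leaves 14.3 mM of J, so the logarithm is 1.25. That leaves 15.5 mM, and the logarithm becomes 1.17.

6. Objection: J used is not yield, and we reckon 2.87 mM of it going on to Z.J.Z. We commit to 64.1 %.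

7. Teal and green raise the budget to 80.8 mM, more than the charge, so we reckon the excess of 30.7 mM as split between the gas and Z.J.Z. For this split we take dissolved J.Z at the solubility, a choice we expect to flatter both. Teal also doubles the leak back to the gas. Violet and amber shift the dissolved level, and we keep the logarithm. The ranking gives teal, and green gives 80.9 %.

The forecast gave 65 %, 77 % after green and teal as the best change, on the ground that “Gas transfer limits the rate”.

The simulation gives 64.7 %, and 78.1 % after green, with teal best at 17 percentage points against 13 points for green. In the flask, net turnover into J.Z up to the asked time was 69.7 % of the charge. Now take the neighbour flask with 0.085 M of J, and reckon it with the same budget and the same loss level 4.65 mM. The rule leaves about 47.6 mM of J and puts J.Z with L at 42.1 % of that charge. That neighbour flask stands at 42.7 %, with 55.7 % of its J left.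

The constants used here stand for no real mixture; the result is computed.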